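**Retrosynthetic overview**

1. Labels: ring C1 (C=O), C2 (carries C7H2OAc), C3, C4 (CHOH), C5 (quaternary epoxide carbon, carries C1'), C6 (epoxide CH). The strategy rests on C4, a carbinol lying between vinylic C3 and epoxide carbon C5: the cyclohexenone ring is cut at C3–C4 into a Z-β-iodoenone (C1–C3, C7) and a C4 aldehyde held cis on the C5–C6 oxirane, and alkenylchromium addition closes the ring and creates C4.
2. Side chain last: C1'–C2' is cut to the C1' aldehyde of the core (C4–OH free) and an E-alkenyl iodide made from geranyl bromide (propargylation, carboalumination–iodination).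
3. The Z-β-iodoenone comes from an epoxy ynone (HC≡CMgBr on the C1 aldehyde, oxidation) by iodide conjugate addition and aldol capture of formaldehyde.
4. The oxirane (C5, C6) comes from asymmetric epoxidation of a trisubstituted allylic alcohol built from but-2-yne-1,4-diol (trans-hydroalumination–iodination, Stille hydroxymethylation).
5. Ring order: oxirane first (step 5), then the cyclohexenone ring (step 14).

Key step: step 14

**Route**

Step 1
Reactants: 1 but-2-yne-1,4-diol
Product: 2 4-[(4-methoxybenzyl)oxy]but-2-yn-1-ol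
Conditions: NaH (1.0 equiv), 4-methoxybenzyl chloride (1.0 equiv), Bu4NI (cat.), THF/DMF, 0 °C to rt; 1 in threefold excess
Reagents that add atoms: 4-methoxybenzyl chloride, COc1ccc(CCl)cc1
Why: Williamson etherification of the mono-alkoxide, with the excess of symmetric diol keeping dialkylation low; no stereocentre is involved.

Step 2
Reactants: 2 4-[(4-methoxybenzyl)oxy]but-2-yn-1-ol
Product: 4 (2Z)-3-iodo-4-[(4-methoxybenzyl)oxy]but-2-en-1-ol, via cyclic alkenylaluminate 3 (not isolated)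
Conditions: NaAlH2(OCH2CH2OMe)2 (Red-Al), THF, 0 °C to rt; EtOAc; then I2, THF, −78 to 0 °C
Reagents that add atoms: iodine, II
Why: Hydroxyl-directed trans-hydroalumination of the propargylic alcohol puts aluminium on the distal alkyne carbon (C5) in a five-membered aluminate, and iodinolysis with retention gives the Z-iodide with iodine cis to C1H2OH.

Step 3
Reactants: 4 (2Z)-3-iodo-4-[(4-methoxybenzyl)oxy]but-2-en-1-ol
Product: 5 triethyl{[(2Z)-3-iodo-4-[(4-methoxybenzyl)oxy]but-2-en-1-yl]oxy}silane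
Conditions: Et3SiCl, imidazole, CH2Cl2, 0 °C
Reagents that add atoms: chlorotriethylsilane, CC[Si](Cl)(CC)CC
Why: Routine silylation of the primary allylic alcohol, so that the hydroxymethyl group introduced next is the only free hydroxyl and can direct the epoxidation.

Step 4
Reactants: 5 triethyl{[(2Z)-3-iodo-4-[(4-methoxybenzyl)oxy]but-2-en-1-yl]oxy}silane
Product: 6 (2E)-2-{[(4-methoxybenzyl)oxy]methyl}-4-[(triethylsilyl)oxy]but-2-en-1-ol
Conditions: Bu3SnCH2OH (1.5 equiv), Pd(PPh3)4 (5 mol%), 1,4-dioxane, 90 °C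
Reagents that add atoms: (tributylstannyl)methanol, OC[Sn](CCCC)(CCCC)CCCC
Why: Stille cross-coupling transfers the hydroxymethyl group with retention at the alkenyl iodide, so C4 enters cis to C1H2OSiEt3 (E by the sequence rule).

Step 5
Reactants: 6 (2E)-2-{[(4-methoxybenzyl)oxy]methyl}-4-[(triethylsilyl)oxy]but-2-en-1-ol
Product: 7 [(2S,3S)-2-{[(4-methoxybenzyl)oxy]methyl}-3-{[(triethylsilyl)oxy]methyl}oxiran-2-yl]methanol
Conditions: Ti(OiPr)4 (20 mol%), D-(−)-diethyl tartrate (24 mol%), t-BuOOH, 4 Å molecular sieves, CH2Cl2, −20 °C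
Reagents that add atoms: tert-butyl hydroperoxide, CC(C)(C)OO
Why: Sharpless asymmetric epoxidation anchored on the C4 hydroxyl; with D-(−)-diethyl tartrate the titanium peroxo complex delivers oxygen to the alkene face that gives the (2S,3S)-oxirane, and syn addition keeps C4 and C1 cis, which sets C5 and C6.

Step 6
Reactants: 7 [(2S,3S)-2-{[(4-methoxybenzyl)oxy]methyl}-3-{[(triethylsilyl)oxy]methyl}oxiran-2-yl]methanol
Product: 8 tert-butyl{[(2R,3S)-2-{[(4-methoxybenzyl)oxy]methyl}-3-{[(triethylsilyl)oxy]methyl}oxiran-2-yl]methoxy}dimethylsilane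
Conditions: t-BuMe2SiCl, imidazole, DMF, 0 °C to rt
Reagents that add atoms: tert-butylchlorodimethylsilane, CC(C)(C)[Si](C)(C)Cl
Why: Silylation of the primary epoxy alcohol under mild base, which does not trigger epoxide migration; the descriptor at C5 changes only through the sequence rule.

Step 7
Reactants: 8 tert-butyl{[(2R,3S)-2-{[(4-methoxybenzyl)oxy]methyl}-3-{[(triethylsilyl)oxy]methyl}oxiran-2-yl]methoxy}dimethylsilane
Product: 9 (2R,3R)-3-{[tert-butyl(dimethyl)silyl]oxymethyl}-3-{[(4-methoxybenzyl)oxy]methyl}oxirane-2-carbaldehyde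
Conditions: (COCl)2, DMSO, CH2Cl2, −78 to −40 °C; then Et3N, −78 to 0 °C
Reagents that add atoms: none
Why: Swern oxidation in which chlorodimethylsulfonium chloride cleaves the primary triethylsilyl ether and oxidises it directly to the aldehyde, while the primary tert-butyldimethylsilyl ether is inert; the epoxide α-hydrogen does not epimerise.

Step 8
Reactants: 9 (2R,3R)-3-{[tert-butyl(dimethyl)silyl]oxymethyl}-3-{[(4-methoxybenzyl)oxy]methyl}oxirane-2-carbaldehyde; 10 ethynylmagnesium bromide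
Product: 11 1-[(2S,3R)-3-{[tert-butyl(dimethyl)silyl]oxymethyl}-3-{[(4-methoxybenzyl)oxy]methyl}oxiran-2-yl]prop-2-yn-1-ol (both C1 epimers)
Conditions: HC≡CMgBr (1.5 equiv), THF, −78 to −20 °C
Reagents that add atoms: none
Why: Grignard 1,2-addition to the aldehyde; the C1 epimer ratio does not matter because the carbinol is oxidised in step 9.

Step 9
Reactants: 11 1-[(2S,3R)-3-{[tert-butyl(dimethyl)silyl]oxymethyl}-3-{[(4-methoxybenzyl)oxy]methyl}oxiran-2-yl]prop-2-yn-1-ol
Product: 12 1-[(2R,3R)-3-{[tert-butyl(dimethyl)silyl]oxymethyl}-3-{[(4-methoxybenzyl)oxy]methyl}oxiran-2-yl]prop-2-yn-1-one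
Conditions: Dess–Martin periodinane, NaHCO3, CH2Cl2, 0 °C to rt
Reagents that add atoms: none
Why: Dess–Martin oxidation of the propargylic alcohol under buffered, non-nucleophilic conditions that spare the terminal ynone and the epoxide.

Step 10
Reactants: 12 1-[(2R,3R)-3-{[tert-butyl(dimethyl)silyl]oxymethyl}-3-{[(4-methoxybenzyl)oxy]methyl}oxiran-2-yl]prop-2-yn-1-one
Product: 14 (2Z)-1-[(2R,3R)-3-{[tert-butyl(dimethyl)silyl]oxymethyl}-3-{[(4-methoxybenzyl)oxy]methyl}oxiran-2-yl]-2-(hydroxymethyl)-3-iodoprop-2-en-1-one, via iodoallenyl silyl ether 13 (not isolated)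
Conditions: Me3SiI (1.2 equiv), CH2Cl2, −78 °C, 15 min; then monomeric CH2O (from cracked paraformaldehyde, excess), −78 to −50 °C; NaHCO3/Na2S2O3; dilute citric acid, THF/H2O, 0 °C
Reagents that add atoms: iodotrimethylsilane, C[Si](C)(C)I; formaldehyde, C=O
Why: Iodide-promoted Morita–Baylis–Hillman-type α-hydroxyalkylation of a ynone, in which conjugate addition of iodide gives the silyloxyallene and its Mukaiyama-type aldol with formaldehyde at C2 occurs on the allene face opposite iodine, placing iodine cis to the ketone (Z); the ynone is consumed at −78 °C before the silyl iodide can open the epoxide.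

Step 11
Reactants: 14 (2Z)-1-[(2R,3R)-3-{[tert-butyl(dimethyl)silyl]oxymethyl}-3-{[(4-methoxybenzyl)oxy]methyl}oxiran-2-yl]-2-(hydroxymethyl)-3-iodoprop-2-en-1-one
Product: 15 (2Z)-2-{[(2R,3R)-3-{[tert-butyl(dimethyl)silyl]oxymethyl}-3-{[(4-methoxybenzyl)oxy]methyl}oxiran-2-yl]carbonyl}-3-iodoprop-2-en-1-yl acetate
Conditions: AcCl, 2,4,6-collidine, CH2Cl2, −20 to 0 °C
Reagents that add atoms: acetyl chloride, CC(Cl)=O
Why: O-acetylation with a hindered, non-nucleophilic base, which avoids addition–elimination at the β-iodoenone.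

Step 12
Reactants: 15 (2Z)-2-{[(2R,3R)-3-{[tert-butyl(dimethyl)silyl]oxymethyl}-3-{[(4-methoxybenzyl)oxy]methyl}oxiran-2-yl]carbonyl}-3-iodoprop-2-en-1-yl acetate
Product: 16 (2Z)-2-{[(2R,3S)-3-(hydroxymethyl)-3-{[(4-methoxybenzyl)oxy]methyl}oxiran-2-yl]carbonyl}-3-iodoprop-2-en-1-yl acetate
Conditions: HF·pyridine, pyridine, THF, 0 °C to rt
Reagents that add atoms: none
Why: Buffered fluoride desilylation of the primary silyl ether, which leaves the acetate, the benzylic ether, the epoxide and the alkenyl iodide untouched.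

Step 13
Reactants: 16 (2Z)-2-{[(2R,3S)-3-(hydroxymethyl)-3-{[(4-methoxybenzyl)oxy]methyl}oxiran-2-yl]carbonyl}-3-iodoprop-2-en-1-yl acetate
Product: 17 (2Z)-2-{[(2R,3S)-3-formyl-3-{[(4-methoxybenzyl)oxy]methyl}oxiran-2-yl]carbonyl}-3-iodoprop-2-en-1-yl acetate
Conditions: Dess–Martin periodinane, NaHCO3, CH2Cl2, 0 °C to rt; used at once
Reagents that add atoms: none
Why: Dess–Martin oxidation of the neopentyl-type primary alcohol to an aldehyde that has no α-hydrogen and so cannot enolise or epimerise.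

Step 14
Reactants: 17 (2Z)-2-{[(2R,3S)-3-formyl-3-{[(4-methoxybenzyl)oxy]methyl}oxiran-2-yl]carbonyl}-3-iodoprop-2-en-1-yl acetate
Product: 19 [(1R,5S,6R)-5-hydroxy-6-{[(4-methoxybenzyl)oxy]methyl}-2-oxo-7-oxabicyclo[4.1.0]hept-3-en-3-yl]methyl acetate, via alkenylchromium dichloride 18 (not isolated)
Conditions: CrCl2 (8 equiv), NiCl2 (2 mol%), degassed THF–DMF (3:1), rt, slow addition of 17 to 0.005 M
Reagents that add atoms: none
Why: Zerovalent nickel, formed from NiCl2 by CrCl2, inserts into the C3–I bond and hands the alkenyl group to trivalent chromium, and the alkenylchromium species 18 adds to the C4 aldehyde (Nozaki–Hiyama–Kishi reaction). The closest known reaction type is the intramolecular Nozaki–Hiyama–Kishi cyclisation of Z-iodoalkenyl aldehydes, which is also known for Z-β-iodo enoates and enones. The cyclohexenone ring closes in a 6-exo-trig mode through the C3–C4 bond; the cis-epoxide and the Z-alkene hold C3 and C4 within reach, and high dilution suppresses intermolecular coupling. The new stereocentre C4 is controlled by C5 through the rotamer of the formyl group: with C4=O anti to the C5–O bond of the epoxide (dipole minimisation) and syn to C1'H2O(4-methoxybenzyl), C3 can only reach the Si face, which places the C4 hydroxyl trans to the epoxide oxygen. The step needs this facial selectivity and chemoselectivity for the aldehyde: the first is secured by the benzylic ether oxygen, which can share chromium with the aldehyde oxygen in a six-membered chelate that holds the same rotamer and outbids the weakly basic epoxide oxygen, and the second by the inertness of alkenylchromium reagents toward ketones and esters and by the non-enolisable aldehyde.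

Step 15
Reactants: 19 [(1R,5S,6R)-5-hydroxy-6-{[(4-methoxybenzyl)oxy]methyl}-2-oxo-7-oxabicyclo[4.1.0]hept-3-en-3-yl]methyl acetate
Product: 20 [(1R,5S,6S)-6-{[(4-methoxybenzyl)oxy]methyl}-2-oxo-5-[(triethylsilyl)oxy]-7-oxabicyclo[4.1.0]hept-3-en-3-yl]methyl acetate
Conditions: Et3SiOSO2CF3, 2,6-lutidine, CH2Cl2, −78 °C
Reagents that add atoms: triethylsilyl trifluoromethanesulfonate, CC[Si](CC)(CC)OS(=O)(=O)C(F)(F)F
Why: Silylation of the secondary allylic alcohol with a silyl triflate and a hindered base at low temperature, so that no nucleophilic amine meets the enone or the allylic acetate; the descriptor at C5 changes only through the sequence rule.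

Step 16
Reactants: 20 [(1R,5S,6S)-6-{[(4-methoxybenzyl)oxy]methyl}-2-oxo-5-[(triethylsilyl)oxy]-7-oxabicyclo[4.1.0]hept-3-en-3-yl]methyl acetate
Product: 21 [(1R,5S,6S)-6-(hydroxymethyl)-2-oxo-5-[(triethylsilyl)oxy]-7-oxabicyclo[4.1.0]hept-3-en-3-yl]methyl acetate
Conditions: DDQ, CH2Cl2/pH 7 buffer (10:1), 0 °C to rt
Reagents that add atoms: none
Why: Oxidative cleavage of the 4-methoxybenzyl ether by single-electron oxidation of the electron-rich arene; the electron-poor enone, the silyl ether and the acetate do not react.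

Step 17
Reactants: 21 [(1R,5S,6S)-6-(hydroxymethyl)-2-oxo-5-[(triethylsilyl)oxy]-7-oxabicyclo[4.1.0]hept-3-en-3-yl]methyl acetate
Product: 22 [(1R,5S,6S)-6-formyl-2-oxo-5-[(triethylsilyl)oxy]-7-oxabicyclo[4.1.0]hept-3-en-3-yl]methyl acetate
Conditions: Dess–Martin periodinane, NaHCO3, CH2Cl2, 0 °C to rt
Reagents that add atoms: none
Why: Dess–Martin oxidation of the primary alcohol to the non-enolisable C1' aldehyde while C4–O is masked.

Step 18
Reactants: 22 [(1R,5S,6S)-6-formyl-2-oxo-5-[(triethylsilyl)oxy]-7-oxabicyclo[4.1.0]hept-3-en-3-yl]methyl acetate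
Product: 23 [(1R,5S,6R)-6-formyl-5-hydroxy-2-oxo-7-oxabicyclo[4.1.0]hept-3-en-3-yl]methyl acetate
Conditions: HF·pyridine, pyridine, THF, 0 °C; used crude
Reagents that add atoms: none
Why: Fluoride desilylation of the labile secondary triethylsilyl ether frees the C4 hydroxyl, which is wanted as the organising group in step 22; retro-aldol cleavage is blocked because C5 is an epoxide carbon.

Step 19
Reactants: 24 1-(trimethylsilyl)propyne; 25 geranyl bromide
Product: 27 trimethyl[(5E)-6,10-dimethylundeca-5,9-dien-1-yn-1-yl]silane, via lithiated silylpropyne 26 (not isolated)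
Conditions: n-BuLi, THF, −78 °C; then 25, −78 °C to rt
Reagents that add atoms: none
Why: Alkylation of the propargylic lithium reagent by direct SN2 displacement of the primary allylic bromide, which leaves the E-alkene of the geranyl unit untouched.

Step 20
Reactants: 27 trimethyl[(5E)-6,10-dimethylundeca-5,9-dien-1-yn-1-yl]silane
Product: 28 (5E)-6,10-dimethylundeca-5,9-dien-1-yne
Conditions: K2CO3 (cat.), MeOH, rt
Reagents that add atoms: none
Why: Base-catalysed methanolysis of the alkynyl C–Si bond (protodesilylation).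

Step 21
Reactants: 28 (5E)-6,10-dimethylundeca-5,9-dien-1-yne
Product: 30 (1E,5E)-1-iodo-2,6,10-trimethylundeca-1,5,9-triene, via alkenyldimethylalane 29 (not isolated)
Conditions: AlMe3 (2.5 equiv), Cp2ZrCl2 (25 mol%), CH2Cl2, 0 °C to rt; then I2, THF, −30 to 0 °C
Reagents that add atoms: trimethylaluminium, C[Al](C)C; iodine, II
Why: Zirconium-catalysed carboalumination (Negishi) adds methyl and aluminium syn across the terminal alkyne with aluminium on the terminal carbon, and iodinolysis with retention gives the E-iodide.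

Step 22
Reactants: 23 [(1R,5S,6R)-6-formyl-5-hydroxy-2-oxo-7-oxabicyclo[4.1.0]hept-3-en-3-yl]methyl acetate; 30 (1E,5E)-1-iodo-2,6,10-trimethylundeca-1,5,9-triene
Product: 32 [(1R,5S,6R)-5-hydroxy-6-[(1S,2E,6E)-1-hydroxy-3,7,11-trimethyldodeca-2,6,10-trien-1-yl]-2-oxo-7-oxabicyclo[4.1.0]hept-3-en-3-yl]methyl acetate (target), via side-chain alkenylchromium dichloride 31 (not isolated)
Conditions: 30 (3 equiv), CrCl2 (8 equiv), NiCl2 (2 mol%), degassed THF–DMF (3:1), rt
Reagents that add atoms: none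
Why: Intermolecular Nozaki–Hiyama–Kishi addition, selective for the aldehyde over the enone ketone and the acetate and retaining the E-geometry of the iodide; the free C4 hydroxyl (hydrogen bond or chromium chelate) holds C1'=O toward O4 and anti to the epoxide C–O bond, and the alkenyl group should enter on the Si face from the periphery, away from C6, to give the 1'S carbinol.

**Compound list**

1 | but-2-yne-1,4-diol | OCC#CCO | starting material
2 | 4-[(4-methoxybenzyl)oxy]but-2-yn-1-ol | COc1ccc(COCC#CCO)cc1 | intermediate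
3 | cyclic alkenylaluminate (sodium salt, not isolated) | [Na+].COCCO[Al-]1(OCCOC)OCC=C1COCc1ccc(OC)cc1 | intermediate
4 | (2Z)-3-iodo-4-[(4-methoxybenzyl)oxy]but-2-en-1-ol | OC/C=C(\I)COCc1ccc(OC)cc1 | intermediate
5 | triethyl{[(2Z)-3-iodo-4-[(4-methoxybenzyl)oxy]but-2-en-1-yl]oxy}silane | CC[Si](CC)(CC)OC/C=C(\I)COCc1ccc(OC)cc1 | intermediate
6 | (2E)-2-{[(4-methoxybenzyl)oxy]methyl}-4-[(triethylsilyl)oxy]but-2-en-1-ol | OC/C(COCc1ccc(OC)cc1)=C\CO[Si](CC)(CC)CC | intermediate
7 | [(2S,3S)-2-{[(4-methoxybenzyl)oxy]methyl}-3-{[(triethylsilyl)oxy]methyl}oxiran-2-yl]methanol | CC[Si](CC)(CC)OC[C@@H]1O[C@]1(COCc2ccc(OC)cc2)CO | intermediate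
8 | tert-butyl{[(2R,3S)-2-{[(4-methoxybenzyl)oxy]methyl}-3-{[(triethylsilyl)oxy]methyl}oxiran-2-yl]methoxy}dimethylsilane | CC[Si](CC)(CC)OC[C@@H]1O[C@]1(COCc2ccc(OC)cc2)CO[Si](C)(C)C(C)(C)C | intermediate
9 | (2R,3R)-3-{[tert-butyl(dimethyl)silyl]oxymethyl}-3-{[(4-methoxybenzyl)oxy]methyl}oxirane-2-carbaldehyde | O=C[C@@H]1O[C@]1(COCc2ccc(OC)cc2)CO[Si](C)(C)C(C)(C)C | intermediate
10 | ethynylmagnesium bromide | C#C[Mg]Br | starting material
11 | 1-[(2S,3R)-3-{[tert-butyl(dimethyl)silyl]oxymethyl}-3-{[(4-methoxybenzyl)oxy]methyl}oxiran-2-yl]prop-2-yn-1-ol (C1 epimers) | C#CC(O)[C@@H]1O[C@]1(COCc2ccc(OC)cc2)CO[Si](C)(C)C(C)(C)C | intermediate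
12 | 1-[(2R,3R)-3-{[tert-butyl(dimethyl)silyl]oxymethyl}-3-{[(4-methoxybenzyl)oxy]methyl}oxiran-2-yl]prop-2-yn-1-one | C#CC(=O)[C@@H]1O[C@]1(COCc2ccc(OC)cc2)CO[Si](C)(C)C(C)(C)C | intermediate
13 | iodoallenyl silyl ether (not isolated) | IC=C=C(O[Si](C)(C)C)[C@@H]1O[C@]1(COCc2ccc(OC)cc2)CO[Si](C)(C)C(C)(C)C | intermediate
14 | (2Z)-1-[(2R,3R)-3-{[tert-butyl(dimethyl)silyl]oxymethyl}-3-{[(4-methoxybenzyl)oxy]methyl}oxiran-2-yl]-2-(hydroxymethyl)-3-iodoprop-2-en-1-one | I/C=C(CO)\C(=O)[C@@H]1O[C@]1(COCc2ccc(OC)cc2)CO[Si](C)(C)C(C)(C)C | intermediate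
15 | (2Z)-2-{[(2R,3R)-3-{[tert-butyl(dimethyl)silyl]oxymethyl}-3-{[(4-methoxybenzyl)oxy]methyl}oxiran-2-yl]carbonyl}-3-iodoprop-2-en-1-yl acetate | I/C=C(COC(C)=O)\C(=O)[C@@H]1O[C@]1(COCc2ccc(OC)cc2)CO[Si](C)(C)C(C)(C)C | intermediate
16 | (2Z)-2-{[(2R,3S)-3-(hydroxymethyl)-3-{[(4-methoxybenzyl)oxy]methyl}oxiran-2-yl]carbonyl}-3-iodoprop-2-en-1-yl acetate | I/C=C(COC(C)=O)\C(=O)[C@@H]1O[C@]1(COCc2ccc(OC)cc2)CO | intermediate
17 | (2Z)-2-{[(2R,3S)-3-formyl-3-{[(4-methoxybenzyl)oxy]methyl}oxiran-2-yl]carbonyl}-3-iodoprop-2-en-1-yl acetate | I/C=C(COC(C)=O)\C(=O)[C@@H]1O[C@]1(COCc2ccc(OC)cc2)C=O | intermediate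
18 | alkenylchromium dichloride of 17 (trivalent chromium, not isolated) | Cl[Cr](Cl)/C=C(COC(C)=O)\C(=O)[C@@H]1O[C@]1(COCc2ccc(OC)cc2)C=O | intermediate
19 | [(1R,5S,6R)-5-hydroxy-6-{[(4-methoxybenzyl)oxy]methyl}-2-oxo-7-oxabicyclo[4.1.0]hept-3-en-3-yl]methyl acetate | CC(=O)OCC1=C[C@H](O)[C@@]2(COCc3ccc(OC)cc3)O[C@H]2C1=O | intermediate
20 | [(1R,5S,6S)-6-{[(4-methoxybenzyl)oxy]methyl}-2-oxo-5-[(triethylsilyl)oxy]-7-oxabicyclo[4.1.0]hept-3-en-3-yl]methyl acetate | CC(=O)OCC1=C[C@H](O[Si](CC)(CC)CC)[C@@]2(COCc3ccc(OC)cc3)O[C@H]2C1=O | intermediate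
21 | [(1R,5S,6S)-6-(hydroxymethyl)-2-oxo-5-[(triethylsilyl)oxy]-7-oxabicyclo[4.1.0]hept-3-en-3-yl]methyl acetate | CC(=O)OCC1=C[C@H](O[Si](CC)(CC)CC)[C@@]2(CO)O[C@H]2C1=O | intermediate
22 | [(1R,5S,6S)-6-formyl-2-oxo-5-[(triethylsilyl)oxy]-7-oxabicyclo[4.1.0]hept-3-en-3-yl]methyl acetate | CC(=O)OCC1=C[C@H](O[Si](CC)(CC)CC)[C@@]2(C=O)O[C@H]2C1=O | intermediate
23 | [(1R,5S,6R)-6-formyl-5-hydroxy-2-oxo-7-oxabicyclo[4.1.0]hept-3-en-3-yl]methyl acetate | CC(=O)OCC1=C[C@H](O)[C@@]2(C=O)O[C@H]2C1=O | intermediate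
24 | 1-(trimethylsilyl)propyne | CC#C[Si](C)(C)C | starting material
25 | geranyl bromide | CC(C)=CCC/C(C)=C/CBr | starting material
26 | 3-lithio-1-(trimethylsilyl)propyne (not isolated) | [Li]CC#C[Si](C)(C)C | intermediate
27 | trimethyl[(5E)-6,10-dimethylundeca-5,9-dien-1-yn-1-yl]silane | CC(C)=CCC/C(C)=C/CCC#C[Si](C)(C)C | intermediate
28 | (5E)-6,10-dimethylundeca-5,9-dien-1-yne | CC(C)=CCC/C(C)=C/CCC#C | intermediate
29 | dimethyl[(1E,5E)-2,6,10-trimethylundeca-1,5,9-trien-1-yl]alane (not isolated) | C[Al](C)/C=C(\C)CC/C=C(\C)CCC=C(C)C | intermediate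
30 | (1E,5E)-1-iodo-2,6,10-trimethylundeca-1,5,9-triene | I/C=C(\C)CC/C=C(\C)CCC=C(C)C | intermediate
31 | side-chain alkenylchromium dichloride (trivalent chromium, not isolated) | Cl[Cr](Cl)/C=C(\C)CC/C=C(\C)CCC=C(C)C | intermediate
32 | [(1R,5S,6R)-5-hydroxy-6-[(1S,2E,6E)-1-hydroxy-3,7,11-trimethyldodeca-2,6,10-trien-1-yl]-2-oxo-7-oxabicyclo[4.1.0]hept-3-en-3-yl]methyl acetate | CC(=O)OCC1=C[C@H](O)[C@@]2([C@@H](O)/C=C(\C)CC/C=C(\C)CCC=C(C)C)O[C@H]2C1=O | target

**Step count**

Total: 22 steps. Longest linear sequence: 19 steps (steps 1–18 and 22); the side chain takes steps 19–21.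

**Steps most likely to fail**

Step 14 (key step). The facial selectivity at the C4 aldehyde may erode if chromium is held by the epoxide oxygen instead of the benzylic ether oxygen, so that C3 adds to the Re face; reductive opening of the keto epoxide by excess CrCl2 is the second hazard and is limited by short contact time and strictly aprotic medium. The fallback sets out from 17 and accepts the cyclisation as it falls. The epimeric alcohol, [(1R,5R,6R)-5-hydroxy-6-{[(4-methoxybenzyl)oxy]methyl}-2-oxo-7-oxabicyclo[4.1.0]hept-3-en-3-yl]methyl acetate F1, is separated and inverted by a Mitsunobu reaction (ClCH2CO2H, PPh3, diisopropyl azodicarboxylate, toluene, 0 °C). This gives the chloroacetate of the wanted configuration, [(1R,5S,6R)-5-(chloroacetoxy)-6-{[(4-methoxybenzyl)oxy]methyl}-2-oxo-7-oxabicyclo[4.1.0]hept-3-en-3-yl]methyl acetate F2. Its chloroacetyl group is removed with thiourea and NaHCO3 in EtOH, which does not touch the acetate, and the route is rejoined at 19.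

Step 10. The silyl iodide may open the keto epoxide in competition with conjugate addition, and the iodoallenyl silyl ether may capture formaldehyde poorly or lose its Z-geometry by iodide addition–elimination. The fallback sets out from aldehyde 9 and builds the iodoenone without a Lewis-acidic iodide. Pd(PPh3)4-catalysed cis-addition of Me3SiSnBu3 to triethyl(prop-2-yn-1-yloxy)silane gives triethyl{[(2Z)-2-(tributylstannyl)-3-(trimethylsilyl)prop-2-en-1-yl]oxy}silane F3. Tin–lithium exchange (MeLi, THF, −78 °C) and addition to 9 give (2Z)-1-[(2S,3R)-3-{[tert-butyl(dimethyl)silyl]oxymethyl}-3-{[(4-methoxybenzyl)oxy]methyl}oxiran-2-yl]-2-{[(triethylsilyl)oxy]methyl}-3-(trimethylsilyl)prop-2-en-1-ol F4, with silicon cis to C1. Iododesilylation with retention (N-iodosuccinimide, MeCN/ClCH2CN, 0 °C) gives the corresponding (2Z)-3-iodo allylic alcohol F5. Dess–Martin oxidation gives the (2Z)-3-iodo-2-{[(triethylsilyl)oxy]methyl} enone F6. Selective methanolysis of the primary triethylsilyl ether (pyridinium p-toluenesulfonate, MeOH, 0 °C) then returns the route at 14.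

Step 22. The facial selectivity at the C1' aldehyde may be poor if the hydrogen bond or chelate to O4 does not survive in the coordinating solvent, and the free hydroxyl may protonate part of the alkenylchromium reagent. The fallback sets out from the silyl-protected aldehyde 22 and changes from substrate control to reagent control. Coupling of 22 with 30 is run with CrCl2 carrying a chiral oxazoline sulfonamide ligand (Et3N, NiCl2 complex of 2,9-dimethyl-1,10-phenanthroline as catalyst, THF, rt), with the ligand antipode chosen on a model aldehyde for Si-face delivery. This gives [(1R,5S,6S)-6-[(1S,2E,6E)-1-hydroxy-3,7,11-trimethyldodeca-2,6,10-trien-1-yl]-2-oxo-5-[(triethylsilyl)oxy]-7-oxabicyclo[4.1.0]hept-3-en-3-yl]methyl acetate F7. Desilylation with HF·pyridine in THF at 0 °C returns the route at 32.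

**Further compounds**

F1 | step 14 | [(1R,5R,6R)-5-hydroxy-6-{[(4-methoxybenzyl)oxy]methyl}-2-oxo-7-oxabicyclo[4.1.0]hept-3-en-3-yl]methyl acetate | CC(=O)OCC1=C[C@@H](O)[C@@]2(COCc3ccc(OC)cc3)O[C@H]2C1=O
F2 | step 14 | [(1R,5S,6R)-5-(chloroacetoxy)-6-{[(4-methoxybenzyl)oxy]methyl}-2-oxo-7-oxabicyclo[4.1.0]hept-3-en-3-yl]methyl acetate | CC(=O)OCC1=C[C@H](OC(=O)CCl)[C@@]2(COCc3ccc(OC)cc3)O[C@H]2C1=O
F3 | step 10 | triethyl{[(2Z)-2-(tributylstannyl)-3-(trimethylsilyl)prop-2-en-1-yl]oxy}silane | C[Si](C)(C)/C=C(\[Sn](CCCC)(CCCC)CCCC)CO[Si](CC)(CC)CC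
F4 | step 10 | (2Z)-1-[(2S,3R)-3-{[tert-butyl(dimethyl)silyl]oxymethyl}-3-{[(4-methoxybenzyl)oxy]methyl}oxiran-2-yl]-2-{[(triethylsilyl)oxy]methyl}-3-(trimethylsilyl)prop-2-en-1-ol | C[Si](C)(C)/C=C(CO[Si](CC)(CC)CC)\C(O)[C@@H]1O[C@]1(COCc2ccc(OC)cc2)CO[Si](C)(C)C(C)(C)C
F5 | step 10 | (2Z)-1-[(2S,3R)-3-{[tert-butyl(dimethyl)silyl]oxymethyl}-3-{[(4-methoxybenzyl)oxy]methyl}oxiran-2-yl]-3-iodo-2-{[(triethylsilyl)oxy]methyl}prop-2-en-1-ol | I/C=C(CO[Si](CC)(CC)CC)\C(O)[C@@H]1O[C@]1(COCc2ccc(OC)cc2)CO[Si](C)(C)C(C)(C)C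
F6 | step 10 | (2Z)-1-[(2R,3R)-3-{[tert-butyl(dimethyl)silyl]oxymethyl}-3-{[(4-methoxybenzyl)oxy]methyl}oxiran-2-yl]-3-iodo-2-{[(triethylsilyl)oxy]methyl}prop-2-en-1-one | I/C=C(CO[Si](CC)(CC)CC)\C(=O)[C@@H]1O[C@]1(COCc2ccc(OC)cc2)CO[Si](C)(C)C(C)(C)C
F7 | step 22 | [(1R,5S,6S)-6-[(1S,2E,6E)-1-hydroxy-3,7,11-trimethyldodeca-2,6,10-trien-1-yl]-2-oxo-5-[(triethylsilyl)oxy]-7-oxabicyclo[4.1.0]hept-3-en-3-yl]methyl acetate | CC(=O)OCC1=C[C@H](O[Si](CC)(CC)CC)[C@@]2([C@@H](O)/C=C(\C)CC/C=C(\C)CCC=C(C)C)O[C@H]2C1=O
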